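The dihydrofuran ring (O1–C2–C3–C3a–C7a) is cut at C2–C3 and at O1–C7a. This leaves methacrolein and a benzene ring that is nucleophilic at its benzylic carbon C3 (CH2Bpin) and electrophilic at C7a (C–F). In one flask a chiral copper catalyst adds the benzylic boronate to the aldehyde, which makes C3–C2 and sets C2, and the released alkoxide displaces fluoride from C7a. The step exploits that C7a lies para to the C5 isobutyryl group and meta to both oxygen substituents at C4 and C6. It also exploits that O1 arrives bound to C2, so the allylic C2–O bond is never broken. The pyrone is joined last at C7.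

Key step: step 5

Remark: benzofuran numbering (O1, C2, C3, C3a, C4 to C7, C7a) is used for these atoms in all compounds, open precursors included.
Assumption: one enantiomer of DTBM-SEGPHOS is taken to steer the benzyl group to the Re face of methacrolein, which gives the (R)-configuration; that ligand enantiomer is chosen by trial.

Step 1
Reactants: 1 5-fluorobenzene-1,3-diol (5-fluororesorcinol)
Product: 2 1-fluoro-3,5-bis(methoxymethoxy)benzene
Conditions: NaH (2.4 equiv), MOMCl (2.3 equiv), DMF, 0 °C to rt
Reagents that add atoms: chloromethyl methyl ether (MOMCl), COCCl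
Why: Williamson-type O-alkylation of the bis-phenoxide gives the bis-acetal, which withstands the organolithium, palladium, copper and fluoride chemistry ahead and later leaves under mild acid.

Step 2
Reactants: 2 1-fluoro-3,5-bis(methoxymethoxy)benzene; 3 N-methoxy-N,2-dimethylpropanamide (Weinreb amide of isobutyric acid)
Product: 4 1-[4-fluoro-2,6-bis(methoxymethoxy)phenyl]-2-methylpropan-1-one
Conditions: n-BuLi (1.1 equiv), THF–hexane, −20 °C; 3, −78 °C to rt; H2O
Reagents that add atoms: none
Why: Directed ortho-metalation with plain n-BuLi follows coordination, so lithium should settle on the carbon held between the two OMOM groups and not beside fluorine, and the Weinreb ketone synthesis stops at the ketone because the chelated adduct collapses only on work-up.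

Step 3
Reactants: 4 1-[4-fluoro-2,6-bis(methoxymethoxy)phenyl]-2-methylpropan-1-one
Product: 5 1-[3-bromo-4-fluoro-2,6-bis(methoxymethoxy)phenyl]-2-methylpropan-1-one
Conditions: NBS (1.05 equiv), MeCN, 0 °C to rt, dark
Reagents that add atoms: N-bromosuccinimide, O=C1CCC(=O)N1Br
Why: Electrophilic aromatic bromination goes to one of the two equivalent ring positions that lie ortho to one and para to the other OMOM group, and the first bromine together with the acyl group slows a second substitution.

Step 4
Reactants: 5 1-[3-bromo-4-fluoro-2,6-bis(methoxymethoxy)phenyl]-2-methylpropan-1-one; 6 bis[(pinacolato)boryl]methane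
Product: 7 1-{4-fluoro-2,6-bis(methoxymethoxy)-3-[(4,4,5,5-tetramethyl-1,3,2-dioxaborolan-2-yl)methyl]phenyl}-2-methylpropan-1-one
Conditions: Pd[P(t-Bu)3]2 (5 mol %), KOH (8 M aq, 2 equiv), 1,4-dioxane, rt
Reagents that add atoms: none
Why: Suzuki–Miyaura coupling of a geminal diborylmethane works because hydroxide activates one boron whose transfer to divalent palladium is eased by the neighbouring boron, while the benzylic monoboronate formed is too unreactive to couple again.

Step 5
Reactants: 7 1-{4-fluoro-2,6-bis(methoxymethoxy)-3-[(4,4,5,5-tetramethyl-1,3,2-dioxaborolan-2-yl)methyl]phenyl}-2-methylpropan-1-one; 8 methacrolein (2-methylprop-2-enal)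
Product: 10 1-[(2R)-4,6-bis(methoxymethoxy)-2-(prop-1-en-2-yl)-2,3-dihydro-1-benzofuran-5-yl]-2-methylpropan-1-one, via pinacol borate of the R alcohol 9 (not isolated)
Conditions: CuOt-Bu (10 mol %), DTBM-SEGPHOS (11 mol %, enantiomer that gives the required C2 configuration), 8 (2 equiv), THF, 0 °C to rt; volatiles off; CsF (2 equiv), DMF, 80 °C, same flask
Reagents that add atoms: none
Why: Proposed new method: the ligated copper alkoxide exchanges its oxygen ligand for the benzylic carbon of 7 (boron-to-copper transmetalation), the neutral benzylcopper inserts the C=O group of 8 to form C3–C2, and the copper alkoxide so formed transmetalates with the next molecule of 7, which leaves the product as borate 9 and closes the cycle. The closest known reaction type is the enantioselective 1,2-addition of allyl, alkenyl and aryl boronates and of 1,1-diborylalkanes to aldehydes under chiral monovalent copper catalysis, which has not been shown for a simple benzylic boronate. CsF then frees the alkoxide from boron, and it attacks C7a in a 5-exo-trig addition–elimination (SNAr through a Meisenheimer adduct) that expels fluoride and closes the dihydrofuran ring. C2 is the only new stereocentre and is set in the carbonyl insertion by the chiral pocket of DTBM-SEGPHOS on copper (Re-face attack gives R), and the ring closure breaks no bond at C2. The step needs 1,2- over 1,4-addition, favoured by the α-methyl branch of 8 and by a neutral phosphine-bound organocopper in place of a cuprate, aldehyde over ketone selectivity, secured by the two ortho OMOM groups that shield the isobutyryl carbonyl, and substitution at C7a, secured by the para acyl group, the two meta alkoxy groups and the five-membered transition state.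

Step 6
Reactants: 10 1-[(2R)-4,6-bis(methoxymethoxy)-2-(prop-1-en-2-yl)-2,3-dihydro-1-benzofuran-5-yl]-2-methylpropan-1-one
Product: 11 1-[(2R)-4,6-dihydroxy-2-(prop-1-en-2-yl)-2,3-dihydro-1-benzofuran-5-yl]-2-methylpropan-1-one
Conditions: p-TsOH·H2O (20 mol %), MeOH, 45 °C
Reagents that add atoms: none
Why: Acid-catalysed acetal exchange with methanol removes both MOM groups, helped by hydrogen bonding of the freed phenols to the C5 carbonyl, under conditions too mild to protonate the isopropenyl group or ionise the C2–O1 bond, so C2 is untouched.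

Step 7
Reactants: 12 pentan-3-one
Product: 13 trimethyl(pent-2-en-3-yloxy)silane (E/Z mixture)
Conditions: LiN(i-Pr)2 (1.05 equiv), THF, −78 °C; Me3SiCl, −78 °C to rt
Reagents that add atoms: chlorotrimethylsilane, C[Si](C)(C)Cl
Why: Kinetic enolate formation and O-silylation give the silyl enol ether, whose E/Z composition does not matter because the double bond ends inside the pyrone ring.

Step 8
Reactants: 13 trimethyl(pent-2-en-3-yloxy)silane; 14 malonyl dichloride
Product: 15 6-ethyl-4-hydroxy-5-methyl-2H-pyran-2-one
Conditions: Et2O, −78 °C to rt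
Reagents that add atoms: none
Why: C-acylation of the silyl enol ether by one acid chloride and O-acylation of the resulting enol by the other, a known pyrone synthesis from malonyl dichloride, closes the 4-hydroxy-2-pyrone with ethyl at its C6 and methyl at its C5.

Step 9
Reactants: 11 1-[(2R)-4,6-dihydroxy-2-(prop-1-en-2-yl)-2,3-dihydro-1-benzofuran-5-yl]-2-methylpropan-1-one; 15 6-ethyl-4-hydroxy-5-methyl-2H-pyran-2-one
Product: 18 3-{[(2R)-4,6-dihydroxy-5-(2-methylpropanoyl)-2-(prop-1-en-2-yl)-2,3-dihydro-1-benzofuran-7-yl]methyl}-6-ethyl-4-hydroxy-5-methyl-2H-pyran-2-one (CNP0206652.1), via C7 Mannich base 16 (not isolated), via ortho-quinone methide 17 (not isolated)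
Conditions: [Me2N=CH2]I (1.0 equiv), NaOAc (1.1 equiv), MeCN, rt; then 15 (1.2 equiv), 70 °C
Reagents that add atoms: N,N-dimethylmethyleneiminium iodide, C[N+](C)=C.[I-]
Why: A Mannich reaction at C7, the only free ring carbon of 11, followed by thermal loss of dimethylamine gives an ortho-quinone methide that the nucleophilic C3 of pyrone 15 catches in a Michael addition with rearomatisation, and because all of 11 is aminomethylated before heating no free arene competes with 15 and C2 is not touched.

Compound list
1 | 5-fluorobenzene-1,3-diol | Oc1cc(O)cc(F)c1 | starting material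
2 | 1-fluoro-3,5-bis(methoxymethoxy)benzene | COCOc1cc(F)cc(OCOC)c1 | intermediate
3 | N-methoxy-N,2-dimethylpropanamide | CON(C)C(=O)C(C)C | starting material
4 | 1-[4-fluoro-2,6-bis(methoxymethoxy)phenyl]-2-methylpropan-1-one | CC(C)C(=O)c1c(OCOC)cc(F)cc1OCOC | intermediate
5 | 1-[3-bromo-4-fluoro-2,6-bis(methoxymethoxy)phenyl]-2-methylpropan-1-one | CC(C)C(=O)c1c(OCOC)cc(F)c(Br)c1OCOC | intermediate
6 | bis[(pinacolato)boryl]methane | CC1(C)OB(CB2OC(C)(C)C(C)(C)O2)OC1(C)C | starting material
7 | benzylic pinacol boronate of the fluoro ketone | CC(C)C(=O)c1c(OCOC)cc(F)c(CB2OC(C)(C)C(C)(C)O2)c1OCOC | intermediate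
8 | methacrolein | C=C(C)C=O | starting material
9 | pinacol borate of (2R)-1-aryl-3-methylbut-3-en-2-ol | C=C(C)[C@H](OB1OC(C)(C)C(C)(C)O1)Cc1c(F)cc(OCOC)c(C(=O)C(C)C)c1OCOC | intermediate
10 | 1-[(2R)-4,6-bis(methoxymethoxy)-2-(prop-1-en-2-yl)-2,3-dihydro-1-benzofuran-5-yl]-2-methylpropan-1-one | C=C(C)[C@H]1Cc2c(OCOC)c(C(=O)C(C)C)c(OCOC)cc2O1 | intermediate
11 | 1-[(2R)-4,6-dihydroxy-2-(prop-1-en-2-yl)-2,3-dihydro-1-benzofuran-5-yl]-2-methylpropan-1-one | C=C(C)[C@H]1Cc2c(O)c(C(=O)C(C)C)c(O)cc2O1 | intermediate
12 | pentan-3-one | CCC(=O)CC | starting material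
13 | trimethyl(pent-2-en-3-yloxy)silane (E/Z mixture) | CC=C(CC)O[Si](C)(C)C | intermediate
14 | malonyl dichloride | O=C(Cl)CC(=O)Cl | starting material
15 | 6-ethyl-4-hydroxy-5-methyl-2H-pyran-2-one | CCc1oc(=O)cc(O)c1C | intermediate
16 | C7 dimethylaminomethyl derivative of 11 | C=C(C)[C@H]1Cc2c(O)c(C(=O)C(C)C)c(O)c(CN(C)C)c2O1 | intermediate
17 | ortho-quinone methide (C6 carbonyl, C7 methylene) | C=C(C)[C@H]1CC2=C(O1)C(=C)C(=O)C(C(=O)C(C)C)=C2O | intermediate
18 | CNP0206652.1 | C=C(C)[C@H]1Cc2c(O)c(C(=O)C(C)C)c(O)c(Cc3c(O)c(C)c(CC)oc3=O)c2O1 | target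

Total step count: 9. Longest linear sequence: 7 (steps 1 to 6 and 9).

Steps most likely to fail

1. Step 5.
- What may go wrong: slow boron-to-copper transfer with competing protodeboronation, conjugate instead of carbonyl addition, poor facial selectivity, or a sluggish ring closure.
- Fallback with known chemistry, from 7 back to 10: s-BuLi (THF, −78 °C) converts 7 into the lithium sec-butyl borate complex F1. This complex benzylates 8 to give the racemic allylic alcohol F2.
- Dess–Martin oxidation gives the enone F3. Corey–Bakshi–Shibata reduction with the (S)-methyl oxazaborolidine and BH3·SMe2, with the isopropenyl group acting as the large substituent, gives the (R)-alcohol F4.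
- KN(SiMe3)2 in THF–DMF at 60 °C closes the ring by SNAr to 10. The two bonds are then made in separate flasks.

2. Step 4.
- What may go wrong: slow oxidative addition and transmetalation at a bromide flanked by F and OMOM, and base-induced protodeboronation of the benzylic boronate.
- Fallback without palladium, from 5 back to 7: bromine–magnesium exchange with i-PrMgCl·LiCl (THF, −20 °C) gives the arylmagnesium chloride F5.
- 2-(Chloromethyl)-4,4,5,5-tetramethyl-1,3,2-dioxaborolane converts F5 into the chloromethyl borate complex F6. Warming triggers the 1,2-aryl shift with loss of chloride (Matteson homologation) to 7.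

3. Step 9.
- What may go wrong: incomplete aminomethylation followed by self-coupling of the arene, slow loss of dimethylamine, or acid-induced migration of the isopropenyl double bond on long heating.
- Fallback, from 11 and 15 back to 18: Vilsmeier–Haack formylation (POCl3, DMF, 0 °C; aq NaOAc) gives the C7 aldehyde F7.
- A three-component reductive alkylation with 15, L-proline (cat.) and Hantzsch ester in CH2Cl2 at rt runs through the Knoevenagel adduct F8. Hydride transfer reduces F8 in situ to 18.

Further compounds
F1 | step 5 | lithium sec-butyl borate complex of 7 | [Li+].CCC(C)[B-]1(Cc2c(F)cc(OCOC)c(C(=O)C(C)C)c2OCOC)OC(C)(C)C(C)(C)O1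
F2 | step 5 | racemic 1-[4-fluoro-3-(2-hydroxy-3-methylbut-3-en-1-yl)-2,6-bis(methoxymethoxy)phenyl]-2-methylpropan-1-one | C=C(C)C(O)Cc1c(F)cc(OCOC)c(C(=O)C(C)C)c1OCOC
F3 | step 5 | 1-[6-fluoro-2,4-bis(methoxymethoxy)-3-(2-methylpropanoyl)phenyl]-3-methylbut-3-en-2-one | C=C(C)C(=O)Cc1c(F)cc(OCOC)c(C(=O)C(C)C)c1OCOC
F4 | step 5 | (R)-enantiomer of F2 | C=C(C)[C@H](O)Cc1c(F)cc(OCOC)c(C(=O)C(C)C)c1OCOC
F5 | step 4 | arylmagnesium chloride from 5 | CC(C)C(=O)c1c(OCOC)cc(F)c([Mg]Cl)c1OCOC
F6 | step 4 | aryl(chloromethyl) pinacol borate complex, chloromagnesium salt | CC(C)C(=O)c1c(OCOC)cc(F)c([B-]2(CCl)OC(C)(C)C(C)(C)O2)c1OCOC.[Mg+2].[Cl-]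
F7 | step 9 | (2R)-4,6-dihydroxy-5-(2-methylpropanoyl)-2-(prop-1-en-2-yl)-2,3-dihydro-1-benzofuran-7-carbaldehyde | C=C(C)[C@H]1Cc2c(O)c(C(=O)C(C)C)c(O)c(C=O)c2O1
F8 | step 9 | Knoevenagel adduct of F7 and 15 | C=C(C)[C@H]1Cc2c(O)c(C(=O)C(C)C)c(O)c(C=C3C(=O)OC(CC)=C(C)C3=O)c2O1
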